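## Analysis of the target

The target is a tetracyclic diterpenoid acetate, C22H34O4. Atoms are numbered as in a labdane. Ring A is C1–C5/C10 (gem-dimethyl C18/C19 on C4, angular methyl C20 on C10). Ring B is C5–C10 (acetoxy on C6, ketone C7, methyl C17 on C8). Ring C is the cyclobutane C8–C15–C14–C9. Ring D is the cyclopentane C9–C11–C12–C13–C14, with hydroxyl and methyl C16 on C13.

C9 belongs to rings B, C and D, and C8–C9–C10 is a row of three fully substituted carbons. There are seven stereocentres (C5, C6, C8, C9, C10, C13, C14):

- rings A/B are trans-fused (H5 α, C20 β);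
- C17 is β, so the cyclobutane (C15 on C8, C14 on C9) lies on the α face and C11 is β;
- rings C/D are cis-fused, and the C13 hydroxyl is cis to H14, on the convex face of the bicyclo[3.2.0]heptane;
- the C6 acetate is β, axial and syn to the axial methyls C19 and C20.

The sensitive groups are the α-acetoxy ketone (C6 can epimerise to the presumably more stable equatorial acetate, and the ester is base-labile), the tertiary carbinol next to the strained ring (acid would dehydrate it or enlarge the ring) and the cyclobutane itself. The difficulty is the quaternary row inside a cis-fused four-membered ring, with the configurations at C9, C13 and C6 all to be taken from the substrate.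

The strategy rests on one feature. With ring C removed, C9 is the end of an allyl unit C17–C8=C9, in which C17 is cis to C11, and C9 is already tied to C13 through C11–C12. An enol ether oxygen bridging C13 and C17 therefore gives a seven-membered allyl vinyl ether whose exocyclic methylene (C14) can be handed to C9 on the α face, closing ring D.

## Retrosynthetic reasoning

**C6–O (acetate).** The acetate is removed first, back to ketone 23 by way of enol acetate 25 and its epoxide 26. Direct electrophilic acetoxylation would come from the open α face and give the equatorial epimer. Instead the acetoxy group is moved from O7 to C6 across the β face with inversion (26 → 27), so the same facial bias places it axial. C6 is the only enolisable carbon of 23. The tertiary alcohol is silylated (22 → 23) only for these steps.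

**C13–O.** Alcohol 22 comes from the exocyclic alkene 21 by Markovnikov hydration on the convex face. Addition of a methyl nucleophile to a C13 ketone would put carbon, not oxygen, on that face, hence the alkene.

**C8–C15 (ring C).** The cyclobutane is opened at C8–C15, not at C14–C15 or C8–C9. This bond can be formed by an enolate tied to its electrophile: enolate 20, formed only at C8 by hydride addition to the exo-methylene ketone 19, displaces the tosylate on C15. The tether (C15 on C14, α on C9) fixes the new quaternary centre C8, and the same hydride turns C17 into the C8 methyl.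

**Functional group changes, 19 back to 15.** The tosylate comes from the primary alcohol, the C7 ketone from allylic alcohol 16 (allylic oxidation of the C8=C17 alkene of 15), and the C13 methylene (C16) from the ketone. C7 is oxidised before C13 is methylenated, so that only one alkene with allylic hydrogens is present at the oxidation.

**C14–C15.** C15 is removed from 15 as formaldehyde: an aldol reaction at C14 of enone 12 through dienolate 13. The C11=C12 double bond of 12 (from 11) serves to leave C14 as the only acidic position; the saturated ketone would enolise toward the less hindered C12.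

**C9–C14 (key disconnection).** Spiro ketone 11 is cut between the spiro carbon and the ketone α-carbon, a retro-Claisen operation to methylene oxepene 10. This removes ring D, the quaternary centre and the C9 stereocentre in one cut and leaves a flat, fused tricycle. The oxygen must sit on C17 and not on ring carbon C7: C7 is trans to C11 across C8=C9, so a C13–O–C7 bridge would require an E-alkene in a seven-membered ring, whereas C17 is cis to C11. The forward shift has to deliver C14 to the α face; the axial methyl C20 next to C9 should ensure this.

**C13=C14 and C17–O.** Enol ether 10 comes from lactone 9 by carbonyl methylenation. Lactone 9 is the Baeyer–Villiger product of the β,γ-unsaturated ketone 8, the allylic carbon C17 migrating. Ring D of the target is thus, for the moment, the six-membered ring C of a podocarpane.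

**Position of the alkene.** Ketone 8 needs the alkene at C8=C9, out of conjugation. Deconjugation of enone 5 would move it toward C7; Birch reduction of anisole 6 (through 7) places it without ambiguity. Anisole 6 comes from enone 5 by oxidative aromatisation, which gives up the C9 stereocentre that the key step rebuilds.

**C8–C17 and the starting material.** Enone 5 is the aldol condensation product of diketone 3 (through ketol 4), and 3 arises by oxidative cleavage of both alkenes of manool 1 (through 2). Manool supplies rings A and B with C5 and C10 in the required configuration.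

## Alternatives that were turned down

**Alternative 1:** Rings A and B are disconnected at C4–C5 and C9–C10. In the forward sense MeAlCl2 opens a terminal epoxide and the chain folds in a cation–olefin bicyclisation. The terminating nucleophile is the γ-carbon (C9) of a silyl dienol ether built on a preformed ring C/D bicycle. The product is A1.

- For: it is convergent, forms two rings and sets C5, C10 and C9 in one step, takes absolute configuration from an enantiopure epoxide, and makes the cyclobutane early by routine chemistry. On convergence and on forging the C9–C10 bond directly it is stronger than the chosen route.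
- Against: the last bond joins a tertiary cation to a fully substituted carbon of a strained dienol ether, where proton loss or attack at the α-carbon is easier. A1 also carries oxygen where the target has none (C3 hydroxyl, C11 ketone), lacks it at C6 and still needs hydration at C13, so a long redox sequence follows.
- Comparison: the chosen route never has to form C9–C10, because the decalin with C5 and C10 is bought from the chiral pool; it pays with a long linear sequence.

**Alternative 2:** Rings B and C are disconnected together at C8–C9. A ring-A-fused cyclooctadienone is photo-isomerised to its strained E,Z isomer, which closes thermally by conrotatory 4π electrocyclisation to the cyclobutene-fused acetoxy ketone A2. Ring D would follow from the side-chain ketone.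

- For: the acetoxy ketone is in place before the key step, the cis ring fusion follows from the pericyclic rules, and few steps remain afterwards. On end-game step economy and on the C6 acetate it is stronger than the chosen route.
- Against: the eight-membered dienone with the C6 acetate and the quaternary C10 is itself a hard target. The closure must create two adjacent quaternary carbons next to C10 with no clear control of which face closes. The α-acetoxy ketone is a photolabile chromophore.
- Comparison: the chosen route sets C9 in a thermal step with a clear facial bias (C20) and C8 through a tether, and uses no photochemistry.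

**Alternative 3:** Ring B is disconnected at C9–C10. TiCl4 ionises a tertiary chloride on ring A and the cation is captured by the junction carbon of the bicyclic silyl dienol ether, giving A3.

- For: it is the shortest way to the carbon skeleton, the C6=C7 alkene of A3 is a good handle for the C6/C7 oxygens, and less surplus oxygen is carried than in A1.
- Against: elimination of HCl competes with capture between two fully substituted carbons. The trans ring fusion must come from face selection on a planar C10 cation with only C5 to guide it. α- versus γ-attack of the dienol ether is open. The C11 ketone must still be removed and C13 hydrated.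
- Comparison: the chosen route takes the A/B ring fusion from the starting material and controls every later centre by ring constraints, at the cost of length and of an unproven key step.

Key step: step 7

**Remarks on the chemistry.**
- The carbon numbered C17 in 5–19 is the ring carbon between C13 and C8 of the podocarpane (the ketone methyl of 3).
- C14 and C16 come from the titanium methylidene reagent (steps 6 and 12) and C15 from formaldehyde (step 9).
- C7 of 16–18 is oxidised in step 14, so its configuration does not matter; the 7α-alcohol is drawn.
- Ketol 4 is drawn as the trans-fused 8β-alcohol.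

## Steps

Step 1
Reactants: 1 (+)-manool, (13R)-labda-8(17),14-dien-13-ol
Product: 3 14,15,17-trinorlabdane-8,13-dione, via keto hydroxy aldehyde 2 (not isolated)
Conditions: O3, CH2Cl2–MeOH, −78 °C; Me2S; then NaIO4, THF–H2O, 20 °C
Reagents that add atoms: ozone, [O-][O+]=O
Why: Ozonolysis cleaves both terminal alkenes, and periodate then cuts the α-hydroxy aldehyde between C13 and C14 (glycol-type cleavage) to leave the methyl ketone. The stereocentres of the decalin are not touched.

Step 2
Reactants: 3 14,15,17-trinorlabdane-8,13-dione
Product: 5 podocarp-8(14)-en-13-one, via ketol 4 (not isolated)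
Conditions: KOH, MeOH, reflux
Reagents that add atoms: none
Why: Intramolecular aldol condensation: the methyl ketone enolate adds to the C8 ketone to close a six-membered ring, and the ketol loses water to the conjugated enone. The methyl carbon becomes the ring carbon called C17 from here on.

Step 3
Reactants: 5 podocarp-8(14)-en-13-one
Product: 6 13-methoxypodocarpa-8,11,13-triene
Conditions: I2 (1.1 equiv), MeOH, reflux
Reagents that add atoms: methanol, CO
Why: Iodine-mediated oxidative aromatisation of a cyclohexenone in methanol (dienol ether formation, iodination, loss of HI) should give the anisole. C9 is made trigonal on purpose so that the next step can place the alkene at C8=C9.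

Step 4
Reactants: 6 13-methoxypodocarpa-8,11,13-triene
Product: 8 podocarp-8-en-13-one, via dihydroanisole 7 (not isolated)
Conditions: Li, NH3(l), THF, t-BuOH, −33 °C; then (CO2H)2, MeOH–H2O, 20 °C
Reagents that add atoms: water, O
Why: Birch reduction of a 6-methoxytetralin-type arene leaves the tetrasubstituted ring-fusion alkene C8=C9 and the enol ether. Hydrolysis with oxalic acid frees the ketone without moving the alkene into conjugation.

Step 5
Reactants: 8 podocarp-8-en-13-one
Product: 9 17-hydroxy-14,15,16-trinorlabd-8-en-13-oic acid 13,17-lactone (seven-membered)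
Conditions: (Me3SiO)2, Me3SiOTf (cat.), CH2Cl2, −40 °C
Reagents that add atoms: bis(trimethylsilyl) peroxide, C[Si](C)(C)OO[Si](C)(C)C
Why: Baeyer–Villiger oxidation in which the allylic CH2 (C17) migrates in preference to C12. The silyl peroxide activated by silyl triflate attacks the ketone and is not an epoxidising agent for the tetrasubstituted alkene.

Step 6
Reactants: 9 17-hydroxy-14,15,16-trinorlabd-8-en-13-oic acid 13,17-lactone
Product: 10 13,17-epoxy-15,16-dinorlabda-8,13-diene (2-methylene oxepene fused to ring B at C8=C9)
Conditions: Cp2Ti(Cl)CH2AlMe2, pyridine (cat.), THF–toluene, −40 → 20 °C; filtration through basic Al2O3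
Reagents that add atoms: Cp2Ti(Cl)CH2AlMe2, C[Al](C)C[Ti](Cl)(C1C=CC=C1)C1C=CC=C1
Why: Carbonyl methylenation of a lactone by the titanium methylidene; the non-basic reagent leaves the allylic C–O bond intact. The enol ether is acid-labile and is used at once.

Step 7
Reactants: 10 13,17-epoxy-15,16-dinorlabda-8,13-diene
Product: 11 9,14-cyclo-15,16-dinorlabd-8(17)-en-13-one (spiro cyclopentanone, C14 on the α face of C9)
Conditions: decalin, 200 °C, sealed silylated tube, 2,6-di-tert-butyl-4-methylphenol (cat.)
Reagents that add atoms: none
Why: Proposed new method: on heating, the allylic C17–O bond breaks while the exocyclic methylene C14 bonds to C9 in a concerted suprafacial [3,3] shift through a chair-like six-atom array (C14=C13–O–C17–C8=C9) spanned by the C11–C12 tether, so the oxepene contracts to the cyclopentanone, the ring B alkene moves to C8=C17, and formation of the ketone makes the step irreversible. The closest known reaction types are the thermal Claisen rearrangement of 2-methylene oxacycles made by titanium methylenation of lactones (a ring expansion when the allyl unit is an exocyclic vinyl group) and the Ireland–Claisen ring contraction of unsaturated macrolactones; contraction of a seven-membered enol ether in which the enol ether carbon stays inside the new ring has not been shown. Ring D closes five-membered with the enol ether double bond inside the forming ring (endo to C13=C14, exo to C8=C9), which forces the C13 substituents out of plane in a bicyclo[3.2.1]-like transition state and is why a high temperature is planned. The tether is cis to C17 on the tetrasubstituted alkene, so both ends of the array can be reached; an oxygen on ring carbon C7 would be trans to the tether and could not react this way. The only new stereocentre, C9, is set by the axial methyl C20 on C10, which closes the upper face, so C14 adds axially from below and C11 moves up. The step needs the [3,3] bond (C14 to C9) in preference to a 1,3-recombination at C17, which would give a ring-enlarged cycloheptenone; a non-polar medium, silylated glass and the absence of Lewis acid are chosen to favour the concerted path.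

Step 8
Reactants: 11 9,14-cyclo-15,16-dinorlabd-8(17)-en-13-one
Product: 12 9,14-cyclo-15,16-dinorlabda-8(17),11-dien-13-one
Conditions: IBX (2-iodoxybenzoic acid), DMSO–toluene, 75 °C
Reagents that add atoms: none
Why: Dehydrogenation of a ketone with IBX; only C11–C12 can be desaturated because C9 carries no hydrogen. The enone leaves C14 as the only enolisable position.

Step 9
Reactants: 12 9,14-cyclo-15,16-dinorlabda-8(17),11-dien-13-one
Product: 14 15-hydroxy-9,14-cyclo-16-norlabda-8(17),11-dien-13-one (CH2OH on the ring D face turned to C8), via lithium dienolate 13 (not isolated)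
Conditions: LiN(i-Pr)2, THF, −78 °C; CH2O (monomeric, THF), −78 °C; AcOH
Reagents that add atoms: formaldehyde, C=O
Why: α′-Deprotonation gives the cross-conjugated dienolate, which undergoes an aldol reaction with formaldehyde at C14. Formaldehyde should approach the ring D face turned to C8, because the other face lies against the axial hydrogen on C1, so C15 ends on the side from which it can later reach C8. The centre can still epimerise toward this less crowded isomer until step 12.

Step 10
Reactants: 14 15-hydroxy-9,14-cyclo-16-norlabda-8(17),11-dien-13-one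
Product: 15 15-hydroxy-9,14-cyclo-16-norlabd-8(17)-en-13-one
Conditions: [(Ph3P)CuH]6 (0.35 equiv), H2O (2 equiv), THF, 20 °C
Reagents that add atoms: none
Why: Copper hydride conjugate reduction of the enone. The isolated 1,1-disubstituted alkene and the ketone are not reduced, and the β-hydroxy ketone meets no base.

Step 11
Reactants: 15 15-hydroxy-9,14-cyclo-16-norlabd-8(17)-en-13-one
Product: 16 7α,15-dihydroxy-9,14-cyclo-16-norlabd-8(17)-en-13-one
Conditions: SeO2 (0.5 equiv), t-BuOOH, CH2Cl2, 20 °C
Reagents that add atoms: tert-butyl hydroperoxide, CC(C)(C)OO; selenium dioxide, O=[Se]=O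
Why: Allylic hydroxylation by SeO2 (ene reaction, then [2,3] shift). C7 carries the only allylic hydrogens of the C8=C17 alkene, since C9 is quaternary.

Step 12
Reactants: 16 7α,15-dihydroxy-9,14-cyclo-16-norlabd-8(17)-en-13-one
Product: 17 9,14-cyclolabda-8(17),13(16)-diene-7α,15-diol
Conditions: Cp2Ti(Cl)CH2AlMe2 (4 equiv), pyridine (cat.), THF, −40 → 0 °C
Reagents that add atoms: Cp2Ti(Cl)CH2AlMe2, C[Al](C)C[Ti](Cl)(C1C=CC=C1)C1C=CC=C1
Why: Titanium methylidene olefination of a hindered, enolisable ketone under non-basic conditions, so neither retro-aldol cleavage nor elimination of the β-hydroxy ketone is expected; the hydroxyl groups are carried as alkoxides by the excess reagent. The step follows step 11 so that only one alkene with allylic hydrogens was present at the oxidation.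

Step 13
Reactants: 17 9,14-cyclolabda-8(17),13(16)-diene-7α,15-diol
Product: 18 7α-hydroxy-9,14-cyclolabda-8(17),13(16)-dien-15-yl 4-toluenesulfonate
Conditions: TsCl (1.1 equiv), pyridine, DMAP (cat.), CH2Cl2, 0 °C
Reagents that add atoms: 4-toluenesulfonyl chloride, Cc1ccc(cc1)S(Cl)(=O)=O
Why: Sulfonylation of the primary alcohol in preference to the hindered secondary allylic alcohol.

Step 14
Reactants: 18 7α-hydroxy-9,14-cyclolabda-8(17),13(16)-dien-15-yl 4-toluenesulfonate
Product: 19 7-oxo-9,14-cyclolabda-8(17),13(16)-dien-15-yl 4-toluenesulfonate
Conditions: MnO2, CH2Cl2, 20 °C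
Reagents that add atoms: none
Why: MnO2 oxidises only the allylic alcohol. The α-methylene ketone cannot isomerise into the ring because C9 has no hydrogen; it is used directly.

Step 15
Reactants: 19 7-oxo-9,14-cyclolabda-8(17),13(16)-dien-15-yl 4-toluenesulfonate
Product: 21 8,15:9,14-dicyclolabd-13(16)-en-7-one (C17 β, cyclobutane on the α face), via potassium enolate 20 (not isolated)
Conditions: KBH(s-Bu)3 (1.05 equiv), THF, −78 °C; then 20 °C
Reagents that add atoms: none
Why: Conjugate hydride addition to the β-unsubstituted enone gives the C7(O)=C8 enolate regiospecifically and turns C17 into the C8 methyl; the enolate carbon then displaces the tosylate in a 4-exo-tet closure (reductive alkylation). C15 hangs from C14 on the lower face of ring B, so the bond can only form there, which places C17 β and makes the cyclobutane cis-fused. O-Alkylation is excluded because the enolate oxygen is trans to C9.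

Step 16
Reactants: 21 8,15:9,14-dicyclolabd-13(16)-en-7-one
Product: 22 13-hydroxy-8,15:9,14-dicyclolabdan-7-one (OH cis to H14)
Conditions: Co(acac)2 (cat.), PhSiH3, O2 (1 atm), THF, 20 °C
Reagents that add atoms: dioxygen, O=O
Why: Mukaiyama hydration: hydrogen atom transfer to the CH2 terminus gives the tertiary C13 radical, which should be trapped by O2 on the convex face of the cis-bicyclo[3.2.0]heptane, anti to C15, so that OH ends cis to H14. Trapping by O2 is expected to be faster than opening of the cyclobutylcarbinyl radical.

Step 17
Reactants: 22 13-hydroxy-8,15:9,14-dicyclolabdan-7-one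
Product: 23 13-(trimethylsilyloxy)-8,15:9,14-dicyclolabdan-7-one
Conditions: Me3SiOTf, 2,6-lutidine, CH2Cl2, −78 °C
Reagents that add atoms: trimethylsilyl trifluoromethanesulfonate, C[Si](C)(C)OS(=O)(=O)C(F)(F)F
Why: Silylation of the tertiary alcohol, so that the next step acylates only the enolate. At −78 °C with lutidine the hindered ketone is not enolised.

Step 18
Reactants: 23 13-(trimethylsilyloxy)-8,15:9,14-dicyclolabdan-7-one
Product: 25 13-(trimethylsilyloxy)-8,15:9,14-dicyclolabd-6-en-7-yl acetate, via potassium enolate 24 (not isolated)
Conditions: KN(SiMe3)2, THF, −78 °C; Ac2O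
Reagents that add atoms: acetic anhydride, CC(=O)OC(C)=O
Why: C6 is the only enolisable position, and the potassium enolate is O-acylated by the anhydride to the enol acetate.

Step 19
Reactants: 25 13-(trimethylsilyloxy)-8,15:9,14-dicyclolabd-6-en-7-yl acetate
Product: 26 6α,7α-epoxy-13-(trimethylsilyloxy)-8,15:9,14-dicyclolabdan-7β-yl acetate
Conditions: dimethyldioxirane, acetone–CH2Cl2, 0 °C; evaporation, no chromatography
Reagents that add atoms: dimethyldioxirane, CC1(C)OO1
Why: Epoxidation of the enol acetate from the lower face, because the upper face of C6=C7 is closed by the axial methyls C19 and C20 and by C17. The neutral reagent leaves only acetone, so the acid-sensitive epoxy acetate is not exposed to silica.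

Step 20
Reactants: 26 6α,7α-epoxy-13-(trimethylsilyloxy)-8,15:9,14-dicyclolabdan-7β-yl acetate
Product: 28 6β-acetoxy-13-hydroxy-8,15:9,14-dicyclolabdan-7-one (CNP0330581.1), via silyl ether 27 (not isolated)
Conditions: toluene, 110 °C, base-washed glass; then HF·pyridine, THF, 0 °C
Reagents that add atoms: none
Why: Thermal rearrangement of an enol ester epoxide: the acetoxy group migrates intramolecularly from C7 to C6 across the upper face with inversion at C6 while the epoxide oxygen becomes the ketone, which should give the axial 6β-acetate. Acid catalysis, which leads to retention, is kept out by base-washed glass; buffered HF·pyridine then removes the silyl ether without epimerising C6.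

## Compound list

1 | (+)-manool, (13R)-labda-8(17),14-dien-13-ol | C=C[C@](C)(O)CC[C@@H]1[C@@]2(C)CCCC(C)(C)[C@@H]2CCC1=C | starting material
2 | (13R)-13-hydroxy-8-oxo-15,17-dinorlabdan-14-al | O=C[C@](C)(O)CC[C@@H]1[C@@]2(C)CCCC(C)(C)[C@@H]2CCC1=O | intermediate
3 | 14,15,17-trinorlabdane-8,13-dione | CC(=O)CC[C@@H]1[C@@]2(C)CCCC(C)(C)[C@@H]2CCC1=O | intermediate
4 | 8β-hydroxypodocarpan-13-one | O=C1CC[C@H]2[C@](O)(C1)CC[C@H]1C(C)(C)CCC[C@]21C | intermediate
5 | podocarp-8(14)-en-13-one | O=C1CC[C@H]2C(=C1)CC[C@H]1C(C)(C)CCC[C@]21C | intermediate
6 | 13-methoxypodocarpa-8,11,13-triene | COc1ccc2c(c1)CC[C@H]1C(C)(C)CCC[C@]21C | intermediate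
7 | 13-methoxypodocarpa-8,12-diene | COC1=CCC2=C(C1)CC[C@H]1C(C)(C)CCC[C@]21C | intermediate
8 | podocarp-8-en-13-one | O=C1CCC2=C(C1)CC[C@H]1C(C)(C)CCC[C@]21C | intermediate
9 | 17-hydroxy-14,15,16-trinorlabd-8-en-13-oic acid 13,17-lactone | O=C1CCC2=C(CO1)CC[C@H]1C(C)(C)CCC[C@]21C | intermediate
10 | 13,17-epoxy-15,16-dinorlabda-8,13-diene (methylene oxepene) | C=C1CCC2=C(CO1)CC[C@H]1C(C)(C)CCC[C@]21C | intermediate
11 | 9,14-cyclo-15,16-dinorlabd-8(17)-en-13-one (C14 α on C9) | O=C1CC[C@@]2(C1)C(=C)CC[C@H]1C(C)(C)CCC[C@]21C | intermediate
12 | 9,14-cyclo-15,16-dinorlabda-8(17),11-dien-13-one | O=C1C=C[C@@]2(C1)C(=C)CC[C@H]1C(C)(C)CCC[C@]21C | intermediate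
13 | lithium 9,14-cyclo-15,16-dinorlabda-8(17),11,13-trien-13-olate | [Li+].[O-]C1C=C[C@@]2(C=1)C(=C)CC[C@H]1C(C)(C)CCC[C@]21C | intermediate
14 | 15-hydroxy-9,14-cyclo-16-norlabda-8(17),11-dien-13-one | O=C1C=C[C@@]2([C@@H]1CO)C(=C)CC[C@H]1C(C)(C)CCC[C@]21C | intermediate
15 | 15-hydroxy-9,14-cyclo-16-norlabd-8(17)-en-13-one | O=C1CC[C@@]2([C@@H]1CO)C(=C)CC[C@H]1C(C)(C)CCC[C@]21C | intermediate
16 | 7α,15-dihydroxy-9,14-cyclo-16-norlabd-8(17)-en-13-one | O=C1CC[C@@]2([C@@H]1CO)C(=C)[C@H](O)C[C@H]1C(C)(C)CCC[C@]21C | intermediate
17 | 9,14-cyclolabda-8(17),13(16)-diene-7α,15-diol | C=C1CC[C@@]2([C@@H]1CO)C(=C)[C@H](O)C[C@H]1C(C)(C)CCC[C@]21C | intermediate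
18 | 7α-hydroxy-9,14-cyclolabda-8(17),13(16)-dien-15-yl 4-toluenesulfonate | C=C1CC[C@@]2([C@@H]1COS(=O)(=O)c3ccc(C)cc3)C(=C)[C@H](O)C[C@H]1C(C)(C)CCC[C@]21C | intermediate
19 | 7-oxo-9,14-cyclolabda-8(17),13(16)-dien-15-yl 4-toluenesulfonate | C=C1CC[C@@]2([C@@H]1COS(=O)(=O)c3ccc(C)cc3)C(=C)C(=O)C[C@H]1C(C)(C)CCC[C@]21C | intermediate
20 | potassium 15-(tosyloxy)-9,14-cyclolabda-7,13(16)-dien-7-olate | [K+].C=C1CC[C@@]2([C@@H]1COS(=O)(=O)c3ccc(C)cc3)C(C)=C([O-])C[C@H]1C(C)(C)CCC[C@]21C | intermediate
21 | 8,15:9,14-dicyclolabd-13(16)-en-7-one | C1C(=O)[C@@]2(C)C[C@H]3[C@@]2(CCC3=C)[C@@]2(C)CCCC(C)(C)[C@H]12 | intermediate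
22 | 13-hydroxy-8,15:9,14-dicyclolabdan-7-one | C1C(=O)[C@@]2(C)C[C@H]3[C@@]2(CC[C@]3(C)O)[C@@]2(C)CCCC(C)(C)[C@H]12 | intermediate
23 | 13-(trimethylsilyloxy)-8,15:9,14-dicyclolabdan-7-one | C1C(=O)[C@@]2(C)C[C@H]3[C@@]2(CC[C@]3(C)O[Si](C)(C)C)[C@@]2(C)CCCC(C)(C)[C@H]12 | intermediate
24 | potassium 13-(trimethylsilyloxy)-8,15:9,14-dicyclolabd-6-en-7-olate | [K+].C1=C([O-])[C@@]2(C)C[C@H]3[C@@]2(CC[C@]3(C)O[Si](C)(C)C)[C@@]2(C)CCCC(C)(C)[C@H]12 | intermediate
25 | 13-(trimethylsilyloxy)-8,15:9,14-dicyclolabd-6-en-7-yl acetate | C1=C(OC(C)=O)[C@@]2(C)C[C@H]3[C@@]2(CC[C@]3(C)O[Si](C)(C)C)[C@@]2(C)CCCC(C)(C)[C@H]12 | intermediate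
26 | 6α,7α-epoxy-13-(trimethylsilyloxy)-8,15:9,14-dicyclolabdan-7β-yl acetate | [C@H]1(O4)[C@]4(OC(C)=O)[C@@]2(C)C[C@H]3[C@@]2(CC[C@]3(C)O[Si](C)(C)C)[C@@]2(C)CCCC(C)(C)[C@H]12 | intermediate
27 | 6β-acetoxy-13-(trimethylsilyloxy)-8,15:9,14-dicyclolabdan-7-one | CC(=O)O[C@@H]1C(=O)[C@@]2(C)C[C@H]3[C@@]2(CC[C@]3(C)O[Si](C)(C)C)[C@@]2(C)CCCC(C)(C)[C@H]12 | intermediate
28 | 6β-acetoxy-13-hydroxy-8,15:9,14-dicyclolabdan-7-one (CNP0330581.1) | CC(=O)O[C@@H]1C(=O)[C@@]2(C)C[C@H]3[C@@]2(CC[C@]3(C)O)[C@@]2(C)CCCC(C)(C)[C@H]12 | target

## Step count and least certain steps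

Total step count: 20. Longest linear sequence: 20 steps (1 → 28); the route is fully linear.

**Step 7 (key step, proposed new method).** The five-membered closure keeps the enol ether double bond inside the forming ring, so the concerted transition state is strained. Cleavage of the allylic C–O bond into an allyl/enolate or radical pair with recombination at C17 (a 1,3-shift to a ring-enlarged ketone), or acid-induced migration of the exocyclic enol ether double bond into the ring, may then be faster than the [3,3] shift. The fallback uses known chemistry, sets out from 9 and returns at 11. Methanolysis of 9 (NaOMe, MeOH) gives methyl 17-hydroxy-14,15,16-trinorlabd-8-en-13-oate F1. Johnson–Claisen rearrangement of this primary allylic alcohol (MeC(OEt)3, EtCO2H cat., 140 °C) forms the same C9–C14 bond from the lower face through an unconstrained chair and gives the diester F2. Dieckmann condensation (NaH, THF) closes ring D to the β-keto ester F3 or its regioisomer F4. Dealkoxycarbonylation of either (LiCl, wet DMSO, 150 °C) gives 11.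

**Step 5.** The β,γ-double bond may migrate into conjugation under the silyl triflate before oxygen is inserted, or oxidation may occur at the tetrasubstituted alkene instead of the ketone. The fallback sets out from 8 and returns at 9. The dienolate of 8 (KN(SiMe3)2) is hydroxylated at the doubly activated carbon C17 with 2-(phenylsulfonyl)-3-phenyloxaziridine to the α-hydroxy ketone F5. Pb(OAc)4 in MeOH cleaves C13–C17 to the aldehyde ester F6. NaBH4/CeCl3 reduces the enal to the hydroxy ester F1. LiOH gives the hydroxy acid F7, which is lactonised with 2,4,6-trichlorobenzoyl chloride, Et3N and DMAP to 9.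

**Step 15.** The enone may be reduced at the carbonyl, or the hindered tetrasubstituted enolate may be protonated before the slow four-membered closure at a fully substituted carbon, leaving the uncyclised methyl ketone. The fallback sets out from 19 and returns at 21. 1,4-Hydrosilylation with Et3SiH and RhCl(PPh3)3 gives the regiodefined triethylsilyl enol ether F8, which can be purified. MeLi in THF–DMPU then releases the lithium enolate free of borane for the ring closure.

**Step 16.** Trapping of the planar tertiary radical may show poor facial selectivity, or the cyclobutylcarbinyl radical may open. The fallback is polar, sets out from 21 and returns at 22. Dimethyldioxirane epoxidises the exocyclic alkene from the convex face to the spiro-epoxide F9. LiEt3BH opens it at the CH2 carbon and also reduces the C7 ketone, giving the diol F10. Dess–Martin oxidation of the secondary alcohol gives 22.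

**Step 19 (with the rearrangement in step 20).** Epoxidation from the upper face, or acid-catalysed opening of the epoxy acetate with retention, would each deliver the equatorial 6α-acetate; C6 may also epimerise. The fallback sets out from 23 and returns at 27, which is desilylated as in step 20. KN(SiMe3)2/PhNTf2 gives the enol triflate F11. Pd(OAc)2, PPh3, Bu3N and HCO2H reduce it to the C6=C7 alkene F12. m-CPBA gives the α-epoxide F13. Acetic acid opens it trans-diaxially at C6 (C7 is neopentyl) to the 6β-acetoxy-7α-alcohol F14. Dess–Martin oxidation gives 27.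

## Further compounds

F1 | step 7 | methyl 17-hydroxy-14,15,16-trinorlabd-8-en-13-oate | COC(=O)CCC2=C(CO)CC[C@H]1C(C)(C)CCC[C@]21C
F2 | step 7 | diester from Johnson–Claisen rearrangement (C9: CH2CO2Et α, CH2CH2CO2Me β; C8=C17) | COC(=O)CC[C@@]2(CC(=O)OCC)C(=C)CC[C@H]1C(C)(C)CCC[C@]21C
F3 | step 7 | ethyl 13-oxo-9,14-cyclo-15,16-dinorlabd-8(17)-ene-14-carboxylate | O=C1CC[C@@]2(C1C(=O)OCC)C(=C)CC[C@H]1C(C)(C)CCC[C@]21C
F4 | step 7 | regioisomeric β-keto ester (methyl ester on the ring D carbon remote from C9) | O=C1C(C(=O)OC)C[C@@]2(C1)C(=C)CC[C@H]1C(C)(C)CCC[C@]21C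
F5 | step 5 | 17-hydroxypodocarp-8-en-13-one (α-hydroxy ketone, target numbering) | O=C1CCC2=C(C1O)CC[C@H]1C(C)(C)CCC[C@]21C
F6 | step 5 | methyl 17-oxo-14,15,16-trinorlabd-8-en-13-oate | COC(=O)CCC2=C(C=O)CC[C@H]1C(C)(C)CCC[C@]21C
F7 | step 5 | 17-hydroxy-14,15,16-trinorlabd-8-en-13-oic acid | OC(=O)CCC2=C(CO)CC[C@H]1C(C)(C)CCC[C@]21C
F8 | step 15 | 7-(triethylsilyloxy)-9,14-cyclolabda-7,13(16)-dien-15-yl 4-toluenesulfonate | C=C1CC[C@@]2([C@@H]1COS(=O)(=O)c3ccc(C)cc3)C(C)=C(O[Si](CC)(CC)CC)C[C@H]1C(C)(C)CCC[C@]21C
F9 | step 16 | 13,16-epoxy-8,15:9,14-dicyclolabdan-7-one (oxygen cis to H14) | C1C(=O)[C@@]2(C)C[C@H]3[C@@]2(CC[C@@]34CO4)[C@@]2(C)CCCC(C)(C)[C@H]12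
F10 | step 16 | 8,15:9,14-dicyclolabdane-7,13-diol (either C7 epimer) | C1C(O)[C@@]2(C)C[C@H]3[C@@]2(CC[C@]3(C)O)[C@@]2(C)CCCC(C)(C)[C@H]12
F11 | step 19 | 13-(trimethylsilyloxy)-8,15:9,14-dicyclolabd-6-en-7-yl trifluoromethanesulfonate | C1=C(OS(=O)(=O)C(F)(F)F)[C@@]2(C)C[C@H]3[C@@]2(CC[C@]3(C)O[Si](C)(C)C)[C@@]2(C)CCCC(C)(C)[C@H]12
F12 | step 19 | 13-(trimethylsilyloxy)-8,15:9,14-dicyclolabd-6-ene | C1=C[C@@]2(C)C[C@H]3[C@@]2(CC[C@]3(C)O[Si](C)(C)C)[C@@]2(C)CCCC(C)(C)[C@H]12
F13 | step 19 | 6α,7α-epoxy-13-(trimethylsilyloxy)-8,15:9,14-dicyclolabdane | [C@H]1(O4)[C@@H]4[C@@]2(C)C[C@H]3[C@@]2(CC[C@]3(C)O[Si](C)(C)C)[C@@]2(C)CCCC(C)(C)[C@H]12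
F14 | step 19 | 6β-acetoxy-13-(trimethylsilyloxy)-8,15:9,14-dicyclolabdan-7α-ol | CC(=O)O[C@@H]1[C@@H](O)[C@@]2(C)C[C@H]3[C@@]2(CC[C@]3(C)O[Si](C)(C)C)[C@@]2(C)CCCC(C)(C)[C@H]12
A1 | alternative 1 | tetracycle with ring A hydroxyl, ring B tert-butyldimethylsilyl ether and ring D 12-en-11-one | C1[C@H](O[Si](C)(C)C(C)(C)C)[C@@]2(C)C[C@H]3[C@@]2(C(=O)C=C3C)[C@@]2(C)CC[C@H](O)C(C)(C)[C@H]12
A2 | alternative 2 | cyclobutene-fused 6β-acetoxy-7-ketone with dioxolane-protected 3-oxobutyl chain on C9 | CC(=O)O[C@@H]1C(=O)[C@@]2(C)C=C[C@@]2(CCC3(C)OCCO3)[C@@]2(C)CCCC(C)(C)[C@H]12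
A3 | alternative 3 | 8,15:9,14-dicyclolabda-6,12-dien-11-one | C1=C[C@@]2(C)C[C@H]3[C@@]2(C(=O)C=C3C)[C@@]2(C)CCCC(C)(C)[C@H]12
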